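Ring A (C1–C5, C10; labdane numbering) is not closed as a six-membered ring. The carboxyl carbon C18 first sits as a ketone inside a seven-membered ring, between C4 and C5, and is extruded by a Favorskii-type (semibenzilic) ring contraction of the 3α,4α-epoxy ketone. In one operation this forms the C4–C5 bond, the C4 quaternary centre (C19 β, C18 α) and the cis 3α-hydroxy/4α-carboxyl array, the β-hydroxy acid motif O–C3–C4–C18 of ring A. The precursor, a trans-fused bicyclo[5.4.0]undecane epoxy ketone, comes from a Lewis acid-promoted Diels–Alder reaction of 3-methylcyclohept-2-enone with a 2-silyloxydiene carrying the side-chain alkyne, followed by equilibration of C5 and C9.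

Key step: step 9

Remark: labdane numbering is used (ring A C1–C5/C10, ring B C5–C10, side chain C11–C15 on C9, C16 methyl on C13, C17 exocyclic methylene carbon on C8, C18 carboxyl carbon and C19 methyl on C4, C20 methyl on C10; in 6–13 the seven-membered ring is C5–C18–C4–C3–C2–C1–C10); the target is read as (3R,4S,5R,9S,10R) with 3α-OAc and 4α-CO2H; compounds 6–14 are racemic and drawn as the enantiomer that leads on, the absolute configuration being fixed by resolution in step 10; 1 and 5 are taken as catalogue chemicals.

Step 1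
Reactants: 1 hex-5-ynenitrile
Product: 2 6-(trimethylsilyl)hex-5-ynenitrile
Conditions: LiN(i-Pr)2, THF, −78 °C; Me3SiCl, −78 → 0 °C
Reagents that add atoms: chlorotrimethylsilane C[Si](C)(C)Cl
Why: Deprotonation and C-silylation of the terminal alkyne, whose C–H is far more acidic than the α-cyano C–H, masks the alkyne against the Lewis acid, ylide and enolate steps that follow.

Step 2
Reactants: 2 6-(trimethylsilyl)hex-5-ynenitrile
Product: 3 8-(trimethylsilyl)oct-1-en-7-yn-3-one
Conditions: CH2=CHMgBr, THF, 0 → 23 °C; then 1 M HCl, 0 °C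
Reagents that add atoms: vinylmagnesium bromide C=C[Mg]Br; water O
Why: Grignard addition to the nitrile stops at the N-magnesio imine, which cold aqueous acid hydrolyses to the vinyl ketone while the nitrogen leaves as non-nucleophilic ammonium.

Step 3
Reactants: 3 8-(trimethylsilyl)oct-1-en-7-yn-3-one
Product: 4 (3Z)-3-(tert-butyldimethylsilyloxy)-8-(trimethylsilyl)octa-1,3-dien-7-yne
Conditions: t-BuMe2SiOTf, Et3N, Et2O, 0 °C
Reagents that add atoms: tert-butyldimethylsilyl trifluoromethanesulfonate CC(C)(C)[Si](C)(C)OS(=O)(=O)C(F)(F)F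
Why: Soft enolisation of the only enolisable position with silyl triflate and amine base gives the 2-silyloxy-1,3-diene as the (Z)-enol ether, the isomer whose chain points outward in the s-cis diene.

Step 4
Reactants: 4 (3Z)-3-(tert-butyldimethylsilyloxy)-8-(trimethylsilyl)octa-1,3-dien-7-yne; 5 3-methylcyclohept-2-en-1-one
Product: 8 rac trans-fused 8,18-diketone (H5 α, C20 β, 9β-CH2CH2C≡CSiMe3; C1–C4 all CH2), via silyl enol ether cycloadduct 6 (not isolated), via cis-fused diketone 7 (not isolated)
Conditions: AlBr3/AlMe3 (10:1, 0.3 equiv), toluene–CH2Cl2, −5 → 23 °C; then 2 M HCl, THF, 23 °C; then DBU (0.5 equiv), CH2Cl2, 23 °C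
Reagents that add atoms: none
Why: Lewis acid-promoted Diels–Alder reaction of the hindered β-methyl enone with the 2-silyloxydiene, in which the nucleophilic enol ether carbon C9 bonds to the enone β-carbon C10 and so creates the C10 quaternary centre in a cis-fused endo adduct, after which hydrolysis frees the C8 ketone and base equilibration of the two enolisable centres C5 (next to C18=O) and C9 (next to C8=O) should converge all C5/C9 epimers on the trans-fused isomer with the C9 chain equatorial and cis to C20.

Step 5
Reactants: 8 rac trans-fused 8,18-diketone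
Product: 9 rac 8(17)-methylene 18-ketone (8 with C8=C17H2)
Conditions: Ph3PCH3Br (1.3 equiv), KN(SiMe3)2 (1.25 equiv), THF, 0 °C; then 8, 0 → 23 °C
Reagents that add atoms: methyltriphenylphosphonium bromide C[P+](c1ccccc1)(c1ccccc1)c1ccccc1.[Br-]
Why: Wittig methylenation should be selective for the six-membered C8 ketone because cyclohexanones add nucleophiles far faster than cycloheptanones, and C9 already has its thermodynamic configuration so the basic ylide cannot erode it.

Step 6
Reactants: 9 rac 8(17)-methylene 18-ketone
Product: 10 rac 4-(phenylselanyl) 18-ketone (C4 epimers)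
Conditions: LiN(i-Pr)2 (1.1 equiv), THF, −78 °C; PhSeCl (1.05 equiv), −78 °C
Reagents that add atoms: benzeneselenenyl chloride Cl[Se]c1ccccc1
Why: Kinetic deprotonation with the hindered amide base takes place at the C4 methylene and not at the ring-fusion methine C5, and the enolate is selenenylated at −78 °C before the reagent can add to the exocyclic alkene (α-selenenylation of a ketone enolate), the new C4 centre being of no consequence because it becomes sp2.

Step 7
Reactants: 10 rac 4-(phenylselanyl) 18-ketone
Product: 12 rac enone (9 with the C19 methyl on C4 and a C3=C4 double bond conjugated to C18=O), via methylated selenide 11 (not isolated)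
Conditions: LiN(i-Pr)2 (1.1 equiv), THF–DMPU, −78 → 0 °C; MeI; then m-CPBA (1.05 equiv), CH2Cl2, −78 °C; i-Pr2NH, −78 → 23 °C
Reagents that add atoms: iodomethane CI
Why: The selenium-bearing C4–H is now the most acidic proton so the second enolisation and C-methylation are regiospecific, and selenoxide syn-elimination toward the ring methylene C3 should give the conjugated endocyclic 2-methyl enone.

Step 8
Reactants: 12 rac enone
Product: 13 rac 3α,4α-epoxy 18-ketone with free terminal alkyne
Conditions: 30% H2O2, 2 M NaOH (0.3 equiv), MeOH, 0 → 23 °C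
Reagents that add atoms: hydrogen peroxide OO
Why: Nucleophilic (Weitz–Scheffer) epoxidation touches only the electron-poor enone, hydroperoxide adding to C3 and the enolate closing on the exposed α face of the trans-fused bicycle (the β face of the enone lies under the angular C20 methyl), which sets C3 and C4 together as the α-epoxide while the methanolic base cleaves the alkynyl silane.

Step 9
Reactants: 13 rac 3α,4α-epoxy 18-ketone
Product: 14 rac-3α-hydroxy-15,16-dinorlabd-8(17)-en-13-yn-18-oic acid
Conditions: 2 M NaOH, EtOH–H2O, 75 °C; then 1 M HCl, 0 °C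
Reagents that add atoms: sodium hydroxide [Na+].[OH-]
Why: Hydroxide adds to the C18 ketone and the tetrahedral alkoxide pushes the C18–C5 bond onto C4, so that C5 migrates to C4 while the epoxide C4–O bond breaks, the oxygen stays on C3 as the alkoxide and C18 leaves the ring as the carboxylate. The closest known reaction type is the Favorskii-type (semibenzilic) rearrangement of cyclic α,β-epoxy ketones to ring-contracted β-hydroxy acids in aqueous alkali. Ring A is closed by this 1,2-shift, formally a backside three-centre (exo-tet) displacement at C4 by the migrating σ-bond, which contracts the seven-membered ring by one atom. C4 is controlled by the α-epoxide, since inversion puts C18 where the oxygen was (α, cis to O3) and leaves C19 β; C3 keeps its oxygen with retention, and C5 migrates with retention so the trans ring fusion is carried over. The step needs the semibenzilic path to outrun enolisation at C5 (cyclopropanone route) and epoxide opening by hydroxide; carbonyl addition in strongly aqueous base and the anti-periplanar alignment that the flexible seven-membered ring can reach should secure this.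

Step 10
Reactants: 14 rac-3α-hydroxy-15,16-dinorlabd-8(17)-en-13-yn-18-oic acid
Product: 15 1-phenylethylammonium (3R,4S,5R,9S,10R)-3α-hydroxy-15,16-dinorlabd-8(17)-en-13-yn-18-oate
Conditions: 1-phenylethylamine (1.0 equiv) of the appropriate handedness, EtOAc, 60 → 4 °C; recrystallisation to constant rotation
Reagents that add atoms: 1-phenylethylamine CC(N)c1ccccc1
Why: Classical resolution, in which the two diastereomeric ammonium carboxylates differ in solubility so that fractional crystallisation should give the salt of the (3R,4S,5R,9S,10R)-acid and fix the absolute configuration of all five stereocentres (the amine enantiomer used is that with which the wanted salt proves the less soluble one).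

Step 11
Reactants: 15 1-phenylethylammonium salt of the resolved acid
Product: 17 3α,15-dihydroxylabda-8(17),13E-dien-18-oic acid, via free acid 16 (not isolated)
Conditions: 1 M HCl/EtOAc partition; then Me3Al (6 equiv), Cp2ZrCl2 (0.25 equiv), ClCH2CH2Cl, 0 → 23 °C; solvent exchange to THF; n-BuLi, −78 °C; (CH2O)n, −78 → 23 °C; 1 M HCl
Reagents that add atoms: trimethylaluminium C[Al](C)C; paraformaldehyde (formaldehyde unit) C=O
Why: Zirconium-catalysed carboalumination (Negishi) adds methyl and aluminium syn across the terminal alkyne with methyl on the internal carbon, and the derived alkenyl alanate is hydroxymethylated with retention to set the 13E alkene, while the acid and hydroxyl are carried as aluminium carboxylate and alkoxide and the 1,1-disubstituted C8=C17 alkene is inert.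

Step 12
Reactants: 17 3α,15-dihydroxylabda-8(17),13E-dien-18-oic acid
Product: 19 3α,15-diacetoxylabda-8(17),13E-dien-18-oic acid, via mixed anhydride 18 (not isolated)
Conditions: Ac2O, pyridine, 4-(dimethylamino)pyridine (cat.), CH2Cl2, 23 °C; then H2O–THF, 23 °C
Reagents that add atoms: acetic anhydride CC(=O)OC(C)=O
Why: Exhaustive nucleophile-catalysed acetylation esterifies the hindered axial 3α-hydroxyl as well as the primary allylic one, and the aqueous work-up hydrolyses the mixed anhydride formed at the carboxyl group.

Step 13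
Reactants: 19 3α,15-diacetoxylabda-8(17),13E-dien-18-oic acid
Product: 20 3α-acetoxy-15-hydroxylabda-8(17),13E-dien-18-oic acid (CNP0395853.2)
Conditions: K2CO3 (1.5 equiv), MeOH, 0 °C; then 1 M HCl to pH 3
Reagents that add atoms: none
Why: Base-catalysed methanolysis (transesterification) should remove the unhindered primary allylic acetate much faster than the axial 3α-acetate flanked by the quaternary C4, which releases the target.

Compound list
1 | hex-5-ynenitrile | C#CCCCC#N | starting material
2 | 6-(trimethylsilyl)hex-5-ynenitrile | C[Si](C)(C)C#CCCCC#N | intermediate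
3 | 8-(trimethylsilyl)oct-1-en-7-yn-3-one | C=CC(=O)CCCC#C[Si](C)(C)C | intermediate
4 | (3Z)-3-(tert-butyldimethylsilyloxy)-8-(trimethylsilyl)octa-1,3-dien-7-yne | CC(C)(C)[Si](C)(C)O/C(C=C)=C\CCC#C[Si](C)(C)C | intermediate
5 | 3-methylcyclohept-2-en-1-one | CC1=CC(=O)CCCC1 | starting material
6 | rac cis-fused cycloadduct: ring B enol silyl ether C7=C8–OSi(t-Bu)Me2, C18 ketone in the seven-membered ring, H5 cis to C20, C9 chain CH2CH2C≡CSiMe3 trans to C20 | CC(C)(C)[Si](C)(C)OC1=CC[C@H]2[C@](C)(CCCCC2=O)[C@@H]1CCC#C[Si](C)(C)C | intermediate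
7 | rac cis-fused 8,18-diketone (H5 cis to C20, C9 chain trans to C20) | O=C1CC[C@H]2[C@](C)(CCCCC2=O)[C@@H]1CCC#C[Si](C)(C)C | intermediate
8 | rac trans-fused 8,18-diketone (H5 α, C20 β, 9β-CH2CH2C≡CSiMe3) | O=C1CC[C@@H]2[C@](C)(CCCCC2=O)[C@H]1CCC#C[Si](C)(C)C | intermediate
9 | rac 8(17)-methylene 18-ketone | C=C1CC[C@@H]2[C@](C)(CCCCC2=O)[C@H]1CCC#C[Si](C)(C)C | intermediate
10 | rac 4-(phenylselanyl) 18-ketone (C4 epimers, C4 not specified) | C=C1CC[C@@H]2[C@](C)(CCCC([Se]c3ccccc3)C2=O)[C@H]1CCC#C[Si](C)(C)C | intermediate
11 | rac 4-methyl-4-(phenylselanyl) 18-ketone (C4 not specified) | C=C1CC[C@@H]2[C@](C)(CCCC(C)([Se]c3ccccc3)C2=O)[C@H]1CCC#C[Si](C)(C)C | intermediate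
12 | rac enone: 4-methyl, C3=C4, C18=O in the seven-membered ring, C8=C17H2, 9β-CH2CH2C≡CSiMe3 | C=C1CC[C@@H]2[C@](C)(CCC=C(C)C2=O)[C@H]1CCC#C[Si](C)(C)C | intermediate
13 | rac 3α,4α-epoxy 18-ketone (C19 β on C4), C8=C17H2, 9β-CH2CH2C≡CH | C=C1CC[C@@H]2[C@](C)(CC[C@H]3O[C@@]3(C)C2=O)[C@H]1CCC#C | intermediate
14 | rac-3α-hydroxy-15,16-dinorlabd-8(17)-en-13-yn-18-oic acid | C=C1CC[C@@H]2[C@](C)(CC[C@@H](O)[C@@]2(C)C(=O)O)[C@H]1CCC#C | intermediate
15 | 1-phenylethylammonium (3R,4S,5R,9S,10R)-3α-hydroxy-15,16-dinorlabd-8(17)-en-13-yn-18-oate (hand of the amine not drawn, here or in step 10) | C=C1CC[C@@H]2[C@](C)(CC[C@@H](O)[C@@]2(C)C(=O)[O-])[C@H]1CCC#C.CC([NH3+])c1ccccc1 | intermediate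
16 | (3R,4S,5R,9S,10R)-3α-hydroxy-15,16-dinorlabd-8(17)-en-13-yn-18-oic acid (single enantiomer) | C=C1CC[C@@H]2[C@](C)(CC[C@@H](O)[C@@]2(C)C(=O)O)[C@H]1CCC#C | intermediate
17 | 3α,15-dihydroxylabda-8(17),13E-dien-18-oic acid | C=C1CC[C@@H]2[C@](C)(CC[C@@H](O)[C@@]2(C)C(=O)O)[C@H]1CC/C(C)=C/CO | intermediate
18 | acetic 3α,15-diacetoxylabda-8(17),13E-dien-18-oic anhydride | C=C1CC[C@@H]2[C@](C)(CC[C@@H](OC(C)=O)[C@@]2(C)C(=O)OC(C)=O)[C@H]1CC/C(C)=C/COC(C)=O | intermediate
19 | 3α,15-diacetoxylabda-8(17),13E-dien-18-oic acid | C=C1CC[C@@H]2[C@](C)(CC[C@@H](OC(C)=O)[C@@]2(C)C(=O)O)[C@H]1CC/C(C)=C/COC(C)=O | intermediate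
20 | 3α-acetoxy-15-hydroxylabda-8(17),13E-dien-18-oic acid | C=C1CC[C@@H]2[C@](C)(CC[C@@H](OC(C)=O)[C@@]2(C)C(=O)O)[C@H]1CC/C(C)=C/CO | target

Total step count: 13. Longest linear sequence: 13 steps (1 → 20 through steps 1–13; 5 enters at step 4).

Steps most likely to fail

Step 9 (key step). The hydroxide adduct may not rearrange cleanly: enolisation at C5 opens a cyclopropanone pathway that scrambles C5 or places the carboxyl on C5, and direct opening of the epoxide by hydroxide competes. The fallback sets out from 13 and comes back at 14, and runs the contraction as an acid-promoted semipinacol rearrangement. LiBH(s-Bu)3 (THF, −78 °C) should reduce C18 from the α face, since C19 and C20 both screen the β face, to the 18β-hydroxy 3α,4α-epoxide F1 with the hydroxyl trans to the epoxide. Me3SiCl and imidazole give its trimethylsilyl ether F2. BF3·OEt2 (CH2Cl2, −78 °C) opens the epoxide at tertiary C4, and the ring bond C18–C5 migrates, because H18 is syn to the epoxide and cannot. This should give the ring-A 3α-hydroxy 18-aldehyde F3 with the same C3, C4 and C5 configuration. Pinnick oxidation (NaClO2, NaH2PO4, 2-methyl-2-butene) then returns to 14.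

Step 4. The cycloaddition builds a quaternary carbon next to a tertiary one and may stall, or the Lewis acid may consume the silyloxydiene by hydrolysis or oligomerisation before the second bond forms. The fallback sets out from 4 and 5 and comes back at 8, as a two-step polar annulation. TiCl4 (CH2Cl2, −78 °C) promotes the Mukaiyama–Michael addition of 4 to 5 and should give, after work-up, the open-chain vinyl ketone 3-methyl-3-[3-oxo-8-(trimethylsilyl)oct-1-en-7-yn-4-yl]cycloheptan-1-one F4, with the C9–C10 bond formed and ring B still open. KN(SiMe3)2 (THF, −78 → 0 °C) then closes ring B by intramolecular Michael addition of the C5 enolate to the vinyl ketone. The HCl/DBU equilibration of step 4 gives 8.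

Step 8. Poor facial selectivity in the peroxide addition would give the β-epoxide and, after step 9, the C3/C4 epimer. The fallback sets out from 12 and comes back at 13, and delivers the epoxide oxygen from a hydroxyl group. Luche reduction (NaBH4, CeCl3·7H2O, MeOH, −78 °C; hydride from the α face) should give the 18β-allylic alcohol F5. Mitsunobu inversion (4-nitrobenzoic acid, PPh3, diisopropyl azodicarboxylate) gives the 18α-(4-nitrobenzoate) F6. K2CO3 in MeOH frees the 18α-allylic alcohol F7 and cleaves the alkynyl silane. VO(acac)2 with t-BuOOH (CH2Cl2, 0 °C) epoxidises syn to the hydroxyl, on the α face, to give the 3α,4α-epoxy 18α-alcohol F8. Dess–Martin periodinane oxidises C18 back to the ketone 13.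

Further compounds
F1 | step 9 | rac 3α,4α-epoxy 18β-alcohol (13 with C18 reduced, hydroxyl β and trans to the epoxide) | C=C1CC[C@@H]2[C@](C)(CC[C@H]3O[C@@]3(C)[C@@H]2O)[C@H]1CCC#C
F2 | step 9 | trimethylsilyl ether of F1 | C=C1CC[C@@H]2[C@](C)(CC[C@H]3O[C@@]3(C)[C@@H]2O[Si](C)(C)C)[C@H]1CCC#C
F3 | step 9 | rac-3α-hydroxy-15,16-dinorlabd-8(17)-en-13-yn-18-al | C=C1CC[C@@H]2[C@](C)(CC[C@@H](O)[C@@]2(C)C=O)[C@H]1CCC#C
F4 | step 4 | 3-methyl-3-[3-oxo-8-(trimethylsilyl)oct-1-en-7-yn-4-yl]cycloheptan-1-one (racemic, both diastereomers) | C=CC(=O)C(CCC#C[Si](C)(C)C)C1(C)CCCCC(=O)C1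
F5 | step 8 | rac 18β-allylic alcohol (12 with C18 reduced, hydroxyl β) | C=C1CC[C@@H]2[C@](C)(CCC=C(C)[C@@H]2O)[C@H]1CCC#C[Si](C)(C)C
F6 | step 8 | rac 18α-(4-nitrobenzoate) of the inverted allylic alcohol | C=C1CC[C@@H]2[C@](C)(CCC=C(C)[C@H]2OC(=O)c3ccc(cc3)[N+](=O)[O-])[C@H]1CCC#C[Si](C)(C)C
F7 | step 8 | rac 18α-allylic alcohol with free terminal alkyne | C=C1CC[C@@H]2[C@](C)(CCC=C(C)[C@H]2O)[C@H]1CCC#C
F8 | step 8 | rac 3α,4α-epoxy 18α-alcohol | C=C1CC[C@@H]2[C@](C)(CC[C@H]3O[C@@]3(C)[C@H]2O)[C@H]1CCC#C
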